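**Retrosynthetic overview**
- The target is reached from a guaianolide that has the C10=C14–O–C4 enol ether in place, by unmasking the α-methylene lactone and the C15 hydroxyl.
- That guaianolide comes from a fully oxygenated eudesmanolide 1β-mesylate by a single 1,2-shift of C5 from C10 to C1. Ring A (six-membered, C1–C2–C3–C4–C5–C10) contracts to the cyclopentane C1–C5 and ring B expands to the cycloheptane.
- Enabling feature: in the trans-decalin the equatorial C1–OMs bond is antiperiplanar to the C5–C10 bond, and the ether oxygen of the tetrahydrofuran ring C4–O–C14–C10–C5 sits next to C10. A hydride shift from C14 can therefore turn the C10 cation into an oxocarbenium ion and then into the enol ether.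
- The eudesmanolide is built from a 1β-hydroxy-eudesm-4(15)-enolide by C4/C15 oxygenation, C–H oxidation at C8, hypoiodite etherification of C14, and C9/C8 oxygenation with esterification.
- The eudesmanolide skeleton comes from (+)-costunolide by epoxidation and transannular radical cyclisation. Ring order: lactone and ten-membered ring (starting material), rings A and B, tetrahydrofuran, then cyclopentane, cycloheptane and dihydropyran together.

Key step: step 15

Conventions and assumption: eudesmane/guaiane numbering is used and all compounds keep 6βH and 7αH (trans lactone); Teoc = 2-(trimethylsilyl)ethoxycarbonyl; PDP = N,N'-bis(2-pyridylmethyl)-2,2'-bipyrrolidine. C11 of the sulfone adducts is drawn 11βH (protonation on the less hindered face); its configuration is immaterial because C11 returns to sp2 in step 16.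

**Step 1**
Reactants: 1 (+)-costunolide
Product: 2 13-(methylsulfonyl)-11βH-germacra-1(10)E,4E-dien-12,6α-olide
Conditions: MeSO2Na, AcOH, EtOH/H2O, 40 °C
Reagents that add atoms: sodium methanesulfinate, CS(=O)[O-].[Na+]
Why: Sulfa-Michael addition to the α-methylene lactone should mask the acceptor as a β-sulfonyl lactone that survives the oxidants, bases and hydrides of steps 2–15 and is released by E1cB elimination in step 16; C11 is set by protonation of the lactone enolate on the less hindered face.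

**Step 2**
Reactants: 2 13-(methylsulfonyl)-11βH-germacra-1(10)E,4E-dien-12,6α-olide
Product: 3 1β,10α-epoxy-13-(methylsulfonyl)-11βH-germacr-4E-en-12,6α-olide
Conditions: mCPBA (1.05 equiv), NaHCO3, CH2Cl2, 0 °C
Reagents that add atoms: 3-chloroperoxybenzoic acid, OOC(=O)c1cccc(Cl)c1
Why: Prilezhaev epoxidation should take the more exposed C1=C10 alkene (C4=C5 is deactivated by the allylic lactone oxygen) on the outer face of the crown conformer, giving the trans 1β,10α-epoxide stereospecifically from the E alkene.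

**Step 3**
Reactants: 3 1β,10α-epoxy-13-(methylsulfonyl)-11βH-germacr-4E-en-12,6α-olide
Product: 4 1β-hydroxy-13-(methylsulfonyl)-5αH,11βH-eudesm-4(15)-en-12,6α-olide
Conditions: Cp2TiCl2 (2.5 equiv), Mn, THF, rt; aq HCl work-up
Reagents that add atoms: none
Why: Nugent–RajanBabu homolytic epoxide opening by Cp2TiCl (trivalent titanium, formed in the flask) should give the tertiary C10 radical, which adds transannularly to C5 through a chair–chair transition state (6-endo closure, trans-decalin with 10β-CH3 and 5αH, C1–O untouched and hence 1β-OH), after which the C4 radical is trapped by a second Cp2TiCl and loses a C15 hydrogen to leave the exocyclic alkene.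

**Step 4**
Reactants: 4 1β-hydroxy-13-(methylsulfonyl)-5αH,11βH-eudesm-4(15)-en-12,6α-olide
Product: 5 1β-mesyloxy-13-(methylsulfonyl)-5αH,11βH-eudesm-4(15)-en-12,6α-olide
Conditions: MsCl, Et3N, CH2Cl2, 0 °C
Reagents that add atoms: methanesulfonyl chloride, CS(=O)(=O)Cl
Why: O-Sulfonylation of the equatorial secondary alcohol with retention at C1 installs the leaving group of step 15 early, where it is inert at room temperature and also deactivates the ring A C–H bonds for step 9.

**Step 5**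
Reactants: 5 1β-mesyloxy-13-(methylsulfonyl)-5αH,11βH-eudesm-4(15)-en-12,6α-olide
Product: 7 1β-mesyloxy-13-(methylsulfonyl)-4-oxo-15-nor-5αH,11βH-eudesman-12,6α-olide, via ozonide 6 (not isolated)
Conditions: O3, CH2Cl2, −78 °C; then PPh3, −78 °C to rt
Reagents that add atoms: ozone, [O-][O+]=O
Why: Ozonolysis (Criegee mechanism) of the only alkene with reductive work-up gives the C4 ketone without base, so C5 and the β-acyloxy ketone should stay intact.

**Step 6**
Reactants: 7 1β-mesyloxy-13-(methylsulfonyl)-4-oxo-15-nor-5αH,11βH-eudesman-12,6α-olide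
Product: 8 4β-hydroxy-15-[isopropoxy(dimethyl)silyl]-1β-mesyloxy-13-(methylsulfonyl)-5αH,11βH-eudesman-12,6α-olide
Conditions: ClMgCH2SiMe2(Oi-Pr), CeCl3, THF, −78 °C
Reagents that add atoms: [(isopropoxy)dimethylsilyl]methylmagnesium chloride, CC(C)O[Si](C)(C)C[Mg]Cl
Why: Organocerium 1,2-addition of the Tamao hydroxymethyl anion equivalent should occur on the equatorial α side, because the β side of C4 is blocked by the syn-axial C14 methyl, setting 4β-OH and 4α-CH2Si, while the low basicity avoids enolisation and β-elimination of the lactone oxygen.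

**Step 7**
Reactants: 8 4β-hydroxy-15-[isopropoxy(dimethyl)silyl]-1β-mesyloxy-13-(methylsulfonyl)-5αH,11βH-eudesman-12,6α-olide
Product: 9 4β,15-dihydroxy-1β-mesyloxy-13-(methylsulfonyl)-5αH,11βH-eudesman-12,6α-olide
Conditions: H2O2 (30%), KF, KHCO3, THF/MeOH, rt
Reagents that add atoms: hydrogen peroxide, OO
Why: Tamao–Fleming oxidation converts the C15–Si bond into C15–OH without touching a stereocentre, and the bicarbonate medium should be too weakly basic to eliminate the sulfinate or displace the mesylate.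

**Step 8**
Reactants: 9 4β,15-dihydroxy-1β-mesyloxy-13-(methylsulfonyl)-5αH,11βH-eudesman-12,6α-olide
Product: 10 4β-hydroxy-1β-mesyloxy-13-(methylsulfonyl)-15-(Teoc-oxy)-5αH,11βH-eudesman-12,6α-olide
Conditions: 4-nitrophenyl 2-(trimethylsilyl)ethyl carbonate, Et3N, DMAP (cat.), CH2Cl2, rt
Reagents that add atoms: 4-nitrophenyl 2-(trimethylsilyl)ethyl carbonate, C[Si](C)(C)CCOC(=O)Oc1ccc(cc1)[N+](=O)[O-]
Why: Acyl transfer should reach only the primary C15 hydroxyl (the axial tertiary 4β-OH is inert), giving an electron-withdrawing, fluoride-labile carbonate that tolerates steps 9–16.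

**Step 9**
Reactants: 10 4β-hydroxy-1β-mesyloxy-13-(methylsulfonyl)-15-(Teoc-oxy)-5αH,11βH-eudesman-12,6α-olide
Product: 12 4β-hydroxy-1β-mesyloxy-13-(methylsulfonyl)-8-oxo-15-(Teoc-oxy)-5αH,11βH-eudesman-12,6α-olide, via 8α-alcohol 11 (not isolated)
Conditions: Fe(S,S-PDP)(MeCN)2(SbF6)2 (3 × 5 mol %), H2O2, AcOH, MeCN, rt, portionwise addition
Reagents that add atoms: hydrogen peroxide, OO
Why: Iron-catalysed aliphatic C–H oxidation (hydroxylation, then oxidation of the carbinol to the ketone) should select C8, because C2, C3 and C13 are inductively deactivated by the mesylate, the C4 oxygen and the sulfone, C9 is neopentyl, and the tertiary C–H bonds at C5, C7 and C11 lie next to oxygen or carbonyl groups; no stereocentre is created.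

**Step 10**
Reactants: 12 4β-hydroxy-1β-mesyloxy-13-(methylsulfonyl)-8-oxo-15-(Teoc-oxy)-5αH,11βH-eudesman-12,6α-olide
Product: 13 4β,14-epoxy-1β-mesyloxy-13-(methylsulfonyl)-8-oxo-15-(Teoc-oxy)-5αH,11βH-eudesman-12,6α-olide
Conditions: PhI(OAc)2, I2, cyclohexane/CH2Cl2, hν (visible), rt
Reagents that add atoms: none
Why: In this Suárez hypoiodite reaction the O4 alkoxy radical should abstract a hydrogen from the 1,3-diaxial C14 methyl (1,5-hydrogen transfer), and iodination followed by intramolecular substitution closes the tetrahydrofuran C4–O–C14–C10–C5 (5-exo-tet) without change at any stereocentre.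

**Step 11**
Reactants: 13 4β,14-epoxy-1β-mesyloxy-13-(methylsulfonyl)-8-oxo-15-(Teoc-oxy)-5αH,11βH-eudesman-12,6α-olide
Product: 15 4β,14-epoxy-9α-hydroxy-1β-mesyloxy-13-(methylsulfonyl)-8-oxo-15-(Teoc-oxy)-5αH,11βH-eudesman-12,6α-olide, via silyl enol ether 14 (not isolated)
Conditions: LiN(SiMe3)2, Me3SiCl, THF, −78 °C; then DMDO, acetone, −40 °C; aq citric acid
Reagents that add atoms: dimethyldioxirane, CC1(C)OO1
Why: Rubottom oxidation, in which kinetic deprotonation at the C9 methylene rather than the C7 methine gives the C8=C9 silyl enol ether, which should be epoxidised on the α face (the β face is screened by the axial C14 bridge on C10) so that hydrolysis leaves the axial 9α-OH.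

**Step 12**
Reactants: 15 4β,14-epoxy-9α-hydroxy-1β-mesyloxy-13-(methylsulfonyl)-8-oxo-15-(Teoc-oxy)-5αH,11βH-eudesman-12,6α-olide
Product: 16 9α-acetoxy-4β,14-epoxy-1β-mesyloxy-13-(methylsulfonyl)-8-oxo-15-(Teoc-oxy)-5αH,11βH-eudesman-12,6α-olide
Conditions: Ac2O, pyridine, DMAP (cat.), CH2Cl2, 0 °C
Reagents that add atoms: acetic anhydride, CC(=O)OC(C)=O
Why: Acetylation of the only free hydroxyl places the acetate on O9 before O8 exists, and the mild amine base should not epimerise C9.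

**Step 13**
Reactants: 16 9α-acetoxy-4β,14-epoxy-1β-mesyloxy-13-(methylsulfonyl)-8-oxo-15-(Teoc-oxy)-5αH,11βH-eudesman-12,6α-olide
Product: 17 9α-acetoxy-4β,14-epoxy-8β-hydroxy-1β-mesyloxy-13-(methylsulfonyl)-15-(Teoc-oxy)-5αH,11βH-eudesman-12,6α-olide
Conditions: LiBH(s-Bu)3, THF, −78 °C
Reagents that add atoms: none
Why: The bulky hydride should attack C8 along the equatorial α trajectory, since the axial β trajectory is blocked by the syn-axial C14 bridge, giving the axial 8β-alcohol; the trans-diaxial 8β-O/9α-OAc pair cannot reach the cyclic orthoester needed for acetyl migration.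

**Step 14**
Reactants: 17 9α-acetoxy-4β,14-epoxy-8β-hydroxy-1β-mesyloxy-13-(methylsulfonyl)-15-(Teoc-oxy)-5αH,11βH-eudesman-12,6α-olide; 18 (R)-2-methylbutanoic acid
Product: 19 9α-acetoxy-4β,14-epoxy-1β-mesyloxy-8β-[(2R)-2-methylbutanoyloxy]-13-(methylsulfonyl)-15-(Teoc-oxy)-5αH,11βH-eudesman-12,6α-olide
Conditions: DIC, DMAP, CH2Cl2, rt
Reagents that add atoms: none
Why: Steglich esterification of the 8β-hydroxyl should proceed with retention at C8 and at the α-carbon of the acid (no ketene pathway).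

**Step 15**
Reactants: 19 9α-acetoxy-4β,14-epoxy-1β-mesyloxy-8β-[(2R)-2-methylbutanoyloxy]-13-(methylsulfonyl)-15-(Teoc-oxy)-5αH,11βH-eudesman-12,6α-olide
Product: 20 9α-acetoxy-4β,14-epoxy-8β-[(2R)-2-methylbutanoyloxy]-13-(methylsulfonyl)-15-(Teoc-oxy)-1αH,5αH,11βH-guai-10(14)-en-12,6α-olide
Conditions: 2,6-lutidine (3 equiv), (CF3)2CHOH, 60 °C
Reagents that add atoms: none
Why: Proposed new method: ionisation of the equatorial 1β-mesylate is assisted by the antiperiplanar C5–C10 σ bond, so C5 migrates from C10 to C1 (Wagner–Meerwein 1,2-shift), and the C10 cation left behind is quenched by a 1,2-hydride shift from C14, whose C–H bonds are α to the ether oxygen, giving a C14 oxocarbenium ion that 2,6-lutidine deprotonates at C10 to the C10=C14 enol ether. The closest known reaction type is the solvolytic rearrangement of 1β-sulfonyloxy-eudesmanolides to guaianolides, which ends by proton loss to a 10(14)- or 1(10)-alkene; termination by hydride shift through an ether oxygen has not been shown. No ring is closed by cyclisation: ring A (C1–C2–C3–C4–C5–C10) contracts to the cyclopentane C1–C5, ring B expands to the cycloheptane, and the tetrahydrofuran C4–O–C14–C10–C5 becomes the bridged dihydropyran C4–O–C14=C10–C1–C5, all through the one 1,2-shift. C1 (1αH) is set by backside attack of the migrating C5 anti to the mesylate, C5 keeps its configuration as the migrating centre, and C4, C6, C7, C8 and C9 are untouched. The selectivity needed is hydride shift over proton loss and over capture of the cation: loss of H1 would give a bridgehead alkene, loss of H9 a less stabilised enol acetate, and attack by the 9α-acetate carbonyl gives an acetoxonium ion only reversibly in the dry medium, whereas the hydride shift to the oxocarbenium ion is irreversible. The retarding effect of the two β-oxygen atoms on ionisation should be offset by the high ionising power and low nucleophilicity of (CF3)2CHOH.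

**Step 16**
Reactants: 20 9α-acetoxy-4β,14-epoxy-8β-[(2R)-2-methylbutanoyloxy]-13-(methylsulfonyl)-15-(Teoc-oxy)-1αH,5αH,11βH-guai-10(14)-en-12,6α-olide
Product: 21 9α-acetoxy-4β,14-epoxy-8β-[(2R)-2-methylbutanoyloxy]-15-(Teoc-oxy)-1αH,5αH-guaia-10(14),11(13)-dien-12,6α-olide
Conditions: DBU, CH2Cl2, rt
Reagents that add atoms: none
Why: E1cB elimination of methanesulfinate from the β-sulfonyl lactone should regenerate the α-methylene-γ-lactone, the enol ether and the esters being stable to the amidine base.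

**Step 17**
Reactants: 21 9α-acetoxy-4β,14-epoxy-8β-[(2R)-2-methylbutanoyloxy]-15-(Teoc-oxy)-1αH,5αH-guaia-10(14),11(13)-dien-12,6α-olide
Product: 22 9α-acetoxy-4β,14-epoxy-15-hydroxy-8β-[(2R)-2-methylbutanoyloxy]-1αH,5αH-guaia-10(14),11(13)-dien-12,6α-olide (CNP0013863.3)
Conditions: Bu4NF, AcOH (1:1), THF, 0 °C to rt; pH 7 buffer work-up
Reagents that add atoms: none
Why: Fluoride attack on silicon fragments the Teoc carbonate (β-elimination to ethene, CO2 and the alcohol) under buffered, non-acidic conditions, so the free 15-OH should not add to the enol ether and no acyl group should migrate.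

**Compound list**
1 | (+)-costunolide, germacra-1(10)E,4E,11(13)-trien-12,6α-olide | C1C/C(C)=C/CC/C(C)=C/[C@H]2OC(=O)C(=C)[C@@H]21 | starting material
2 | 13-(methylsulfonyl)-11βH-germacra-1(10)E,4E-dien-12,6α-olide | C1C/C(C)=C/CC/C(C)=C/[C@H]2OC(=O)[C@@H](CS(C)(=O)=O)[C@@H]21 | intermediate
3 | 1β,10α-epoxy-13-(methylsulfonyl)-11βH-germacr-4E-en-12,6α-olide | C1C[C@@]3(C)O[C@@H]3CC/C(C)=C/[C@H]2OC(=O)[C@@H](CS(C)(=O)=O)[C@@H]21 | intermediate
4 | 1β-hydroxy-13-(methylsulfonyl)-5αH,11βH-eudesm-4(15)-en-12,6α-olide | CS(=O)(=O)C[C@@H]1C(=O)O[C@H]2[C@H]1CC[C@@]3(C)[C@H](O)CCC(=C)[C@H]23 | intermediate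
5 | 1β-mesyloxy-13-(methylsulfonyl)-5αH,11βH-eudesm-4(15)-en-12,6α-olide | CS(=O)(=O)C[C@@H]1C(=O)O[C@H]2[C@H]1CC[C@@]3(C)[C@H](OS(C)(=O)=O)CCC(=C)[C@H]23 | intermediate
6 | ozonide of 5 (spiro-1,2,4-trioxolane at C4, configuration at C4 undefined) | CS(=O)(=O)C[C@@H]1C(=O)O[C@H]2[C@H]1CC[C@@]3(C)[C@H](OS(C)(=O)=O)CCC4(OOCO4)[C@H]23 | intermediate (not isolated)
7 | 1β-mesyloxy-13-(methylsulfonyl)-4-oxo-15-nor-5αH,11βH-eudesman-12,6α-olide | CS(=O)(=O)C[C@@H]1C(=O)O[C@H]2[C@H]1CC[C@@]3(C)[C@H](OS(C)(=O)=O)CCC(=O)[C@H]23 | intermediate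
8 | 4β-hydroxy-15-[isopropoxy(dimethyl)silyl]-1β-mesyloxy-13-(methylsulfonyl)-5αH,11βH-eudesman-12,6α-olide | CS(=O)(=O)C[C@@H]1C(=O)O[C@H]2[C@H]1CC[C@@]3(C)[C@H](OS(C)(=O)=O)CC[C@@](O)(C[Si](C)(C)OC(C)C)[C@H]23 | intermediate
9 | 4β,15-dihydroxy-1β-mesyloxy-13-(methylsulfonyl)-5αH,11βH-eudesman-12,6α-olide | CS(=O)(=O)C[C@@H]1C(=O)O[C@H]2[C@H]1CC[C@@]3(C)[C@H](OS(C)(=O)=O)CC[C@@](O)(CO)[C@H]23 | intermediate
10 | 4β-hydroxy-1β-mesyloxy-13-(methylsulfonyl)-15-(Teoc-oxy)-5αH,11βH-eudesman-12,6α-olide | CS(=O)(=O)C[C@@H]1C(=O)O[C@H]2[C@H]1CC[C@@]3(C)[C@H](OS(C)(=O)=O)CC[C@@](O)(COC(=O)OCC[Si](C)(C)C)[C@H]23 | intermediate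
11 | 4β,8α-dihydroxy-1β-mesyloxy-13-(methylsulfonyl)-15-(Teoc-oxy)-5αH,11βH-eudesman-12,6α-olide | CS(=O)(=O)C[C@@H]1C(=O)O[C@H]2[C@H]1[C@@H](O)C[C@@]3(C)[C@H](OS(C)(=O)=O)CC[C@@](O)(COC(=O)OCC[Si](C)(C)C)[C@H]23 | intermediate (not isolated)
12 | 4β-hydroxy-1β-mesyloxy-13-(methylsulfonyl)-8-oxo-15-(Teoc-oxy)-5αH,11βH-eudesman-12,6α-olide | CS(=O)(=O)C[C@@H]1C(=O)O[C@H]2[C@H]1C(=O)C[C@@]3(C)[C@H](OS(C)(=O)=O)CC[C@@](O)(COC(=O)OCC[Si](C)(C)C)[C@H]23 | intermediate
13 | 4β,14-epoxy-1β-mesyloxy-13-(methylsulfonyl)-8-oxo-15-(Teoc-oxy)-5αH,11βH-eudesman-12,6α-olide | CS(=O)(=O)C[C@@H]1C(=O)O[C@H]2[C@H]1C(=O)C[C@@]3(CO4)[C@H](OS(C)(=O)=O)CC[C@@]4(COC(=O)OCC[Si](C)(C)C)[C@H]23 | intermediate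
14 | 4β,14-epoxy-1β-mesyloxy-13-(methylsulfonyl)-15-(Teoc-oxy)-8-(trimethylsilyloxy)-5αH,11βH-eudesm-8-en-12,6α-olide | CS(=O)(=O)C[C@@H]1C(=O)O[C@H]2[C@H]1C(O[Si](C)(C)C)=C[C@@]3(CO4)[C@H](OS(C)(=O)=O)CC[C@@]4(COC(=O)OCC[Si](C)(C)C)[C@H]23 | intermediate (not isolated)
15 | 4β,14-epoxy-9α-hydroxy-1β-mesyloxy-13-(methylsulfonyl)-8-oxo-15-(Teoc-oxy)-5αH,11βH-eudesman-12,6α-olide | CS(=O)(=O)C[C@@H]1C(=O)O[C@H]2[C@H]1C(=O)[C@@H](O)[C@@]3(CO4)[C@H](OS(C)(=O)=O)CC[C@@]4(COC(=O)OCC[Si](C)(C)C)[C@H]23 | intermediate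
16 | 9α-acetoxy-4β,14-epoxy-1β-mesyloxy-13-(methylsulfonyl)-8-oxo-15-(Teoc-oxy)-5αH,11βH-eudesman-12,6α-olide | CS(=O)(=O)C[C@@H]1C(=O)O[C@H]2[C@H]1C(=O)[C@@H](OC(C)=O)[C@@]3(CO4)[C@H](OS(C)(=O)=O)CC[C@@]4(COC(=O)OCC[Si](C)(C)C)[C@H]23 | intermediate
17 | 9α-acetoxy-4β,14-epoxy-8β-hydroxy-1β-mesyloxy-13-(methylsulfonyl)-15-(Teoc-oxy)-5αH,11βH-eudesman-12,6α-olide | CS(=O)(=O)C[C@@H]1C(=O)O[C@H]2[C@H]1[C@H](O)[C@@H](OC(C)=O)[C@@]3(CO4)[C@H](OS(C)(=O)=O)CC[C@@]4(COC(=O)OCC[Si](C)(C)C)[C@H]23 | intermediate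
18 | (R)-2-methylbutanoic acid | CC[C@@H](C)C(=O)O | starting material
19 | 9α-acetoxy-4β,14-epoxy-1β-mesyloxy-8β-[(2R)-2-methylbutanoyloxy]-13-(methylsulfonyl)-15-(Teoc-oxy)-5αH,11βH-eudesman-12,6α-olide | CS(=O)(=O)C[C@@H]1C(=O)O[C@H]2[C@H]1[C@H](OC(=O)[C@H](C)CC)[C@@H](OC(C)=O)[C@@]3(CO4)[C@H](OS(C)(=O)=O)CC[C@@]4(COC(=O)OCC[Si](C)(C)C)[C@H]23 | intermediate
20 | 9α-acetoxy-4β,14-epoxy-8β-[(2R)-2-methylbutanoyloxy]-13-(methylsulfonyl)-15-(Teoc-oxy)-1αH,5αH,11βH-guai-10(14)-en-12,6α-olide | CS(=O)(=O)C[C@@H]1C(=O)O[C@H]2[C@H]1[C@H](OC(=O)[C@H](C)CC)[C@@H](OC(C)=O)C1=CO[C@@]3(COC(=O)OCC[Si](C)(C)C)CC[C@@H]1[C@@H]23 | intermediate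
21 | 9α-acetoxy-4β,14-epoxy-8β-[(2R)-2-methylbutanoyloxy]-15-(Teoc-oxy)-1αH,5αH-guaia-10(14),11(13)-dien-12,6α-olide | C=C1C(=O)O[C@H]2[C@H]1[C@H](OC(=O)[C@H](C)CC)[C@@H](OC(C)=O)C1=CO[C@@]3(COC(=O)OCC[Si](C)(C)C)CC[C@@H]1[C@@H]23 | intermediate
22 | 9α-acetoxy-4β,14-epoxy-15-hydroxy-8β-[(2R)-2-methylbutanoyloxy]-1αH,5αH-guaia-10(14),11(13)-dien-12,6α-olide (CNP0013863.3) | C=C1C(=O)O[C@H]2[C@H]1[C@H](OC(=O)[C@H](C)CC)[C@@H](OC(C)=O)C1=CO[C@@]3(CO)CC[C@@H]1[C@@H]23 | target

Total step count: 17. Longest linear sequence: 17 steps (1 to 22).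

**Steps most likely to fail**

Step 15 (Proposed new method). The C10 cation may be intercepted before the hydride shift, by the neighbouring 9α-acetate or by solvent, or ionisation may be so slow that simple elimination of the mesylate competes. The fallback uses known chemistry, sets out from 19 and comes back at 20. The same Wagner–Meerwein shift is run as a classical aqueous solvolysis (acetone/H2O, CaCO3, 80 °C), in which the cation or its acetoxonium form is captured by water on the only open (α) side of C10, giving the 10α-hydroxy-4β,14-epoxy-guaianolide F1. Burgess reagent (toluene, 60 °C) should then dehydrate the tertiary alcohol by syn elimination, which is possible only toward C14 because loss of H1 would give a bridgehead alkene and H9 is anti; this gives 20.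

Step 9. Oxidation may occur at another methylene (C3 or C9) or stall at the alcohol stage. The fallback sets out from 10 and comes back at 12. Enzymatic C–H hydroxylation (whole-cell biotransformation with an engineered cytochrome P450 BM3 variant, glucose, buffer pH 8), a reaction class known to hydroxylate C8 of eudesmanolides, should give the 8α-alcohol 11, which is isolated this time and oxidised with Dess–Martin periodinane to 12.

Step 11. Deprotonation may occur at C7, followed by β-elimination of the lactone carboxylate, or enolisation may be poorly regioselective. The fallback avoids the enolate, sets out from 13 and comes back at 19. Reduction with LiBH(s-Bu)3 should give the 8β-alcohol F2. Burgess syn-dehydration, possible only toward C9 because H7 is anti, gives the C8=C9 alkene F3. Epoxidation with mCPBA on the α face (β face screened by the C14 bridge) gives the 8α,9α-epoxide F4. Trans-diaxial (Fürst–Plattner) opening at C8 by (R)-2-methylbutanoic acid 18 with catalytic camphorsulfonic acid gives the 8β-[(2R)-2-methylbutanoyloxy]-9α-alcohol F5, and acetylation (Ac2O, DMAP) gives 19.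

**Further compounds**
F1 | step 15 | 9α-acetoxy-4β,14-epoxy-10α-hydroxy-8β-[(2R)-2-methylbutanoyloxy]-13-(methylsulfonyl)-15-(Teoc-oxy)-1αH,5αH,11βH-guaian-12,6α-olide | CS(=O)(=O)C[C@@H]1C(=O)O[C@H]2[C@H]1[C@H](OC(=O)[C@H](C)CC)[C@@H](OC(C)=O)[C@]1(O)CO[C@@]3(COC(=O)OCC[Si](C)(C)C)CC[C@@H]1[C@@H]23
F0 | step 9 | none | none
F2 | step 11 | 4β,14-epoxy-8β-hydroxy-1β-mesyloxy-13-(methylsulfonyl)-15-(Teoc-oxy)-5αH,11βH-eudesman-12,6α-olide | CS(=O)(=O)C[C@@H]1C(=O)O[C@H]2[C@H]1[C@H](O)C[C@@]3(CO4)[C@H](OS(C)(=O)=O)CC[C@@]4(COC(=O)OCC[Si](C)(C)C)[C@H]23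
F3 | step 11 | 4β,14-epoxy-1β-mesyloxy-13-(methylsulfonyl)-15-(Teoc-oxy)-5αH,11βH-eudesm-8-en-12,6α-olide | CS(=O)(=O)C[C@@H]1C(=O)O[C@H]2[C@H]1C=C[C@@]3(CO4)[C@H](OS(C)(=O)=O)CC[C@@]4(COC(=O)OCC[Si](C)(C)C)[C@H]23
F4 | step 11 | 4β,14:8α,9α-diepoxy-1β-mesyloxy-13-(methylsulfonyl)-15-(Teoc-oxy)-5αH,11βH-eudesman-12,6α-olide | CS(=O)(=O)C[C@@H]1C(=O)O[C@H]2[C@H]1[C@H]5O[C@H]5[C@@]3(CO4)[C@H](OS(C)(=O)=O)CC[C@@]4(COC(=O)OCC[Si](C)(C)C)[C@H]23
F5 | step 11 | 4β,14-epoxy-9α-hydroxy-1β-mesyloxy-8β-[(2R)-2-methylbutanoyloxy]-13-(methylsulfonyl)-15-(Teoc-oxy)-5αH,11βH-eudesman-12,6α-olide | CS(=O)(=O)C[C@@H]1C(=O)O[C@H]2[C@H]1[C@H](OC(=O)[C@H](C)CC)[C@@H](O)[C@@]3(CO4)[C@H](OS(C)(=O)=O)CC[C@@]4(COC(=O)OCC[Si](C)(C)C)[C@H]23
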